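**Retrosynthetic overview**
- Triene: Heck union of the C4 vinyl group of the epoxyquinol core with a (2E,4E)-5-iodopenta-2,4-dienamide that already carries the bought aminocyclopentenone ring.
- Epoxide (last ring formed): nucleophilic epoxidation of a cross-conjugated 4-silyloxy dienone, anti to the silyloxy group; the dienone arises by E1cB loss of silanol.
- Enamide C–N bond: light-driven nickel coupling of a 2-iodo enone with (2E,4R)-4-methyloct-2-enamide, whose stereocentre is bought in (S)-3-bromo-2-methylpropan-1-ol.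
- Chiral 4-hydroxy-4-vinylcyclohexenone from (−)-quinic acid: the carboxyl carbon is excised at the anode to give the ring ketone, vinyl adds to a C4 ketone under control of the lactone, and O5 then O3 are expelled one after the other, which tells the two sides of the ring apart.
- Ring order: carbocycle bought; temporary γ-lactone closed in step 1 and opened in step 5; epoxide closed in step 11; cyclopentenone ring bought.

Assumption: (S)-3-bromo-2-methylpropan-1-ol, 2-amino-3-hydroxycyclopent-2-en-1-one hydrochloride and (E)-3-iodoprop-2-en-1-ol are catalogue chemicals; locants C1–C6 in the explanations are those of quinic acid.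

Step 1
Reactants: 1 (−)-quinic acid
Product: 2 quinide, (1S,3R,4R,5R)-1,3,4-trihydroxy-6-oxabicyclo[3.2.1]octan-7-one
Conditions: TsOH·H2O (cat.), toluene/DMF, reflux, Dean–Stark
Reagents that add atoms: none
Why: Acid-catalysed lactonisation in which only the C5 hydroxyl is cis to the carboxyl group, so the 1,5-lactone closes selectively and locks the ring in one chair without touching a stereocentre.

Step 2
Reactants: 2 quinide
Product: 3 (1R,3R,4S,5R)-3-[(tert-butyldimethylsilyl)oxy]-1,4-dihydroxy-6-oxabicyclo[3.2.1]octan-7-one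
Conditions: TBSCl, imidazole, DMF, 0 °C → rt
Reagents that add atoms: tert-butyldimethylsilyl chloride, CC(C)(C)[Si](C)(C)Cl
Why: Selective silylation, because in the lactone-locked chair the C3 hydroxyl is equatorial and open whereas the C4 hydroxyl is axial and flanked on both sides and the C1 hydroxyl is tertiary.

Step 3
Reactants: 3 (1R,3R,4S,5R)-3-[(tert-butyldimethylsilyl)oxy]-1,4-dihydroxy-6-oxabicyclo[3.2.1]octan-7-one
Product: 4 (1R,3R,5R)-3-[(tert-butyldimethylsilyl)oxy]-1-hydroxy-6-oxabicyclo[3.2.1]octane-4,7-dione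
Conditions: Dess–Martin periodinane, CH2Cl2, rt
Reagents that add atoms: none
Why: Dess–Martin oxidation of the only secondary alcohol left, under neutral conditions that neither touch the tertiary alcohol nor epimerise the α-oxygenated ketone.

Step 4
Reactants: 4 (1R,3R,5R)-3-[(tert-butyldimethylsilyl)oxy]-1-hydroxy-6-oxabicyclo[3.2.1]octane-4,7-dione
Product: 5 (1R,3R,4R,5R)-3-[(tert-butyldimethylsilyl)oxy]-4-ethenyl-1,4-dihydroxy-6-oxabicyclo[3.2.1]octan-7-one (vinyl takes the place of the former axial C4 hydroxyl: vinyl cis to O3, new hydroxyl cis to the lactone oxygen on C5)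
Conditions: CH2=CHMgBr (3 equiv), THF, −78 → 0 °C; aq NH4Cl
Reagents that add atoms: vinylmagnesium bromide, C=C[Mg]Br
Why: Grignard 1,2-addition to the ketone (faster than attack on the lactone), the nucleophile entering axially on the face anti to the axial C5–O bond of the lactone bridge (Felkin–Anh and steric control by the bought C5 centre in the rigid bicycle), which sets the quaternary C4 carbinol.

Step 5
Reactants: 5 (1R,3R,4R,5R)-3-[(tert-butyldimethylsilyl)oxy]-4-ethenyl-1,4-dihydroxy-6-oxabicyclo[3.2.1]octan-7-one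
Product: 7 (3R,4R,5R)-3-[(tert-butyldimethylsilyl)oxy]-4-ethenyl-4,5-dihydroxycyclohexan-1-one, via lithium carboxylate 6 (not isolated)
Conditions: LiOH, THF/H2O, 0 °C; then MeOH, undivided cell, graphite anode, Pt cathode, constant current (2.5 F mol−1), 10 °C
Reagents that add atoms: none
Why: Saponification frees the α-hydroxy carboxylate, which undergoes anodic non-Kolbe (Hofer–Moest) oxidative decarboxylation to the ring ketone at a potential that spares the cis-diol (which periodate or Pb(OAc)4 would cleave), the alkene and the silyl ether, and leaves C3, C4 and C5 untouched.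

Step 6
Reactants: 7 (3R,4R,5R)-3-[(tert-butyldimethylsilyl)oxy]-4-ethenyl-4,5-dihydroxycyclohexan-1-one
Product: 10 (4R,5R)-5-[(tert-butyldimethylsilyl)oxy]-4-ethenyl-4-[(triethylsilyl)oxy]cyclohex-2-en-1-one, via mesylate 8 (not isolated), via hydroxy enone 9 (not isolated)
Conditions: MsCl, Et3N, CH2Cl2, 0 °C → rt; then 2,6-lutidine, TESOTf, −78 °C
Reagents that add atoms: triethylsilyl trifluoromethanesulfonate, CC[Si](CC)(CC)OS(=O)(=O)C(F)(F)F
Why: The secondary C5 hydroxyl is mesylated selectively and expelled by E1cB elimination with Et3N while the poorer β-silyloxy leaving group at C3 stays, and the tertiary allylic alcohol is then capped as its TES ether in the same flask, so the bought C3 centre now marks which side of the ring is which.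

Step 7
Reactants: 10 (4R,5R)-5-[(tert-butyldimethylsilyl)oxy]-4-ethenyl-4-[(triethylsilyl)oxy]cyclohex-2-en-1-one
Product: 11 (4R,5R)-5-[(tert-butyldimethylsilyl)oxy]-4-ethenyl-2-iodo-4-[(triethylsilyl)oxy]cyclohex-2-en-1-one
Conditions: I2, pyridine, CH2Cl2, rt
Reagents that add atoms: iodine, [I][I]
Why: Johnson α-iodination (conjugate addition of pyridine, iodination of the enolate, loss of pyridine) places iodine on the only enone α-carbon.

Step 8
Reactants: 12 (S)-3-bromo-2-methylpropan-1-ol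
Product: 13 (R)-2-methylhexan-1-ol
Conditions: n-PrMgBr (3 equiv), Li2CuCl4 (cat.), THF, −78 °C → rt; aq NH4Cl
Reagents that add atoms: n-propylmagnesium bromide, CCC[Mg]Br
Why: Copper-catalysed Kochi-type sp3–sp3 coupling of the primary bromide (as its magnesium alkoxide) with the Grignard reagent; the stereocentre does not react and its descriptor changes from S to R only through CIP priorities.

Step 9
Reactants: 13 (R)-2-methylhexan-1-ol
Product: 15 (2E,4R)-4-methyloct-2-enamide, via aldehyde 14 (not isolated)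
Conditions: Dess–Martin periodinane, CH2Cl2, 0 °C; then Ph3P=CHCONH2, rt
Reagents that add atoms: (carbamoylmethylene)triphenylphosphorane, NC(=O)C=P(c1ccccc1)(c1ccccc1)c1ccccc1
Why: Dess–Martin oxidation followed in the same flask by a Wittig reaction with the stabilised, non-basic amide ylide gives the E-enamide and traps the α-chiral aldehyde before it can epimerise.

Step 10
Reactants: 11 (4R,5R)-5-[(tert-butyldimethylsilyl)oxy]-4-ethenyl-2-iodo-4-[(triethylsilyl)oxy]cyclohex-2-en-1-one; 15 (2E,4R)-4-methyloct-2-enamide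
Product: 16 (2E,4R)-N-[(3R,4R)-4-[(tert-butyldimethylsilyl)oxy]-3-ethenyl-6-oxo-3-[(triethylsilyl)oxy]cyclohex-1-en-1-yl]-4-methyloct-2-enamide
Conditions: NiBr2(dme) (10 mol %), 4,4′-di-tert-butyl-2,2′-bipyridine (10 mol %), [Ir(ppy)2(dtbbpy)]PF6 (1 mol %), K3PO4, DMA, blue LEDs (450 nm), 25 °C
Reagents that add atoms: none
Why: Proposed new method: light-driven nickel-catalysed N-alkenylation of a primary carboxamide with a 2-iodo enone at room temperature, in which low-valent nickel inserts into the activated C(sp2)–I bond, the amide binds as amidate, and oxidation of the divalent alkenyl nickel amidate to trivalent nickel by the excited iridium photocatalyst triggers C–N reductive elimination, so the enamide bond forms without the heat and strong base that would expel the β-silyloxy group; the closest known reaction type is the nickel/photoredox N-arylation of amides, carbamates and sulfonamides with aryl halides, not yet shown for 2-halo enones or α,β-unsaturated primary amides; no stereocentre is formed.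

Step 11
Reactants: 16 (2E,4R)-N-[(3R,4R)-4-[(tert-butyldimethylsilyl)oxy]-3-ethenyl-6-oxo-3-[(triethylsilyl)oxy]cyclohex-1-en-1-yl]-4-methyloct-2-enamide
Product: 18 (2E,4R)-N-[(1S,5R,6R)-5-ethenyl-2-oxo-5-[(triethylsilyl)oxy]-7-oxabicyclo[4.1.0]hept-3-en-3-yl]-4-methyloct-2-enamide, via dienone 17 (not isolated)
Conditions: DBU, CH2Cl2, 0 °C → rt; then t-BuOOH (decane), rt
Reagents that add atoms: tert-butyl hydroperoxide, CC(C)(C)OO
Why: E1cB loss of the β-silyloxy group gives the cross-conjugated dienone, and Weitz–Scheffer epoxidation then occurs only at the unsubstituted enone (the amido enone is deactivated, the more so once its N–H is deprotonated) and anti to the bulky, electron-withdrawing OTES group on C4, which sets both epoxide centres cis to the vinyl group.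

Step 12
Reactants: 19 2-(diethoxyphosphoryl)acetic acid; 20 2-amino-3-hydroxycyclopent-2-en-1-one hydrochloride
Product: 21 diethyl [2-[(2-hydroxy-5-oxocyclopent-1-en-1-yl)amino]-2-oxoethyl]phosphonate
Conditions: EDC·HCl, Et3N, DMAP (cat.), CH2Cl2, 0 °C → rt
Reagents that add atoms: none
Why: Carbodiimide amide coupling at the amino group of the vinylogous acid, any O-acyl product rearranging to the N-acyl compound.

Step 13
Reactants: 21 diethyl [2-[(2-hydroxy-5-oxocyclopent-1-en-1-yl)amino]-2-oxoethyl]phosphonate; 22 (E)-3-iodoprop-2-en-1-ol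
Product: 24 (2E,4E)-N-(2-hydroxy-5-oxocyclopent-1-en-1-yl)-5-iodopenta-2,4-dienamide, via iodoacrolein 23 (not isolated)
Conditions: MnO2, LiOH·H2O, 4 Å molecular sieves, THF, rt → 50 °C, dark
Reagents that add atoms: none
Why: Tandem MnO2 oxidation/Horner–Wadsworth–Emmons olefination traps the unstable 3-iodoacrolein as it forms, the stabilised phosphonate giving the new double bond E while the E-iodoalkene is retained.

Step 14
Reactants: 18 (2E,4R)-N-[(1S,5R,6R)-5-ethenyl-2-oxo-5-[(triethylsilyl)oxy]-7-oxabicyclo[4.1.0]hept-3-en-3-yl]-4-methyloct-2-enamide; 24 (2E,4E)-N-(2-hydroxy-5-oxocyclopent-1-en-1-yl)-5-iodopenta-2,4-dienamide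
Product: 25 (2E,4R)-N-[(1S,5R,6R)-5-[(1E,3E,5E)-7-[(2-hydroxy-5-oxocyclopent-1-en-1-yl)amino]-7-oxohepta-1,3,5-trien-1-yl]-2-oxo-5-[(triethylsilyl)oxy]-7-oxabicyclo[4.1.0]hept-3-en-3-yl]-4-methyloct-2-enamide
Conditions: Pd(OAc)2 (10 mol %), n-Bu4NCl, NaHCO3, DMF, 40 °C, dark
Reagents that add atoms: none
Why: Heck reaction under phosphine-free Jeffery conditions, in which the dienylpalladium species adds to the terminal carbon of the vinyl group and syn β-hydride elimination (possible only on that side because C4 is quaternary) gives the E double bond and hence the all-E triene, under conditions mild enough for the epoxy ketone.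

Step 15
Reactants: 25 (2E,4R)-N-[(1S,5R,6R)-5-[(1E,3E,5E)-7-[(2-hydroxy-5-oxocyclopent-1-en-1-yl)amino]-7-oxohepta-1,3,5-trien-1-yl]-2-oxo-5-[(triethylsilyl)oxy]-7-oxabicyclo[4.1.0]hept-3-en-3-yl]-4-methyloct-2-enamide
Product: 26 (2E,4R)-N-[(1S,5R,6R)-5-hydroxy-5-[(1E,3E,5E)-7-[(2-hydroxy-5-oxocyclopent-1-en-1-yl)amino]-7-oxohepta-1,3,5-trien-1-yl]-2-oxo-7-oxabicyclo[4.1.0]hept-3-en-3-yl]-4-methyloct-2-enamide (CNP0259807.5)
Conditions: HF·pyridine, pyridine, THF, 0 °C
Reagents that add atoms: none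
Why: Buffered fluoride cleavage of the tertiary triethylsilyl ether under slightly acidic conditions, which avoids the alkoxide that could trigger a Payne rearrangement of the trans hydroxy epoxide and leaves the enamides, the epoxide and the triene untouched.

**Compound list**
1 | (−)-quinic acid, (1S,3R,4S,5R)-1,3,4,5-tetrahydroxycyclohexane-1-carboxylic acid | O[C@@]1(C(=O)O)C[C@@H](O)[C@@H](O)[C@H](O)C1 | starting material
2 | quinide, (1S,3R,4R,5R)-1,3,4-trihydroxy-6-oxabicyclo[3.2.1]octan-7-one | O[C@@]12C[C@@H](O)[C@@H](O)[C@@H](C1)OC2=O | intermediate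
3 | (1R,3R,4S,5R)-3-[(tert-butyldimethylsilyl)oxy]-1,4-dihydroxy-6-oxabicyclo[3.2.1]octan-7-one | O[C@@]12C[C@@H](O[Si](C)(C)C(C)(C)C)[C@@H](O)[C@@H](C1)OC2=O | intermediate
4 | (1R,3R,5R)-3-[(tert-butyldimethylsilyl)oxy]-1-hydroxy-6-oxabicyclo[3.2.1]octane-4,7-dione | O[C@@]12C[C@@H](O[Si](C)(C)C(C)(C)C)C(=O)[C@@H](C1)OC2=O | intermediate
5 | (1R,3R,4R,5R)-3-[(tert-butyldimethylsilyl)oxy]-4-ethenyl-1,4-dihydroxy-6-oxabicyclo[3.2.1]octan-7-one | O[C@@]12C[C@@H](O[Si](C)(C)C(C)(C)C)[C@@](O)(C=C)[C@@H](C1)OC2=O | intermediate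
6 | lithium (1R,3R,4R,5R)-3-[(tert-butyldimethylsilyl)oxy]-4-ethenyl-1,4,5-trihydroxycyclohexane-1-carboxylate | [Li+].[O-]C(=O)[C@]1(O)C[C@@H](O[Si](C)(C)C(C)(C)C)[C@@](O)(C=C)[C@H](O)C1 | intermediate
7 | (3R,4R,5R)-3-[(tert-butyldimethylsilyl)oxy]-4-ethenyl-4,5-dihydroxycyclohexan-1-one | O=C1C[C@@H](O[Si](C)(C)C(C)(C)C)[C@@](O)(C=C)[C@H](O)C1 | intermediate
8 | (3R,4S,5R)-3-[(tert-butyldimethylsilyl)oxy]-4-ethenyl-4-hydroxy-5-[(methanesulfonyl)oxy]cyclohexan-1-one | O=C1C[C@@H](O[Si](C)(C)C(C)(C)C)[C@@](O)(C=C)[C@H](OS(C)(=O)=O)C1 | intermediate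
9 | (4R,5R)-5-[(tert-butyldimethylsilyl)oxy]-4-ethenyl-4-hydroxycyclohex-2-en-1-one | O=C1C[C@@H](O[Si](C)(C)C(C)(C)C)[C@@](O)(C=C)C=C1 | intermediate
10 | (4R,5R)-5-[(tert-butyldimethylsilyl)oxy]-4-ethenyl-4-[(triethylsilyl)oxy]cyclohex-2-en-1-one | O=C1C[C@@H](O[Si](C)(C)C(C)(C)C)[C@@](O[Si](CC)(CC)CC)(C=C)C=C1 | intermediate
11 | (4R,5R)-5-[(tert-butyldimethylsilyl)oxy]-4-ethenyl-2-iodo-4-[(triethylsilyl)oxy]cyclohex-2-en-1-one | O=C1C[C@@H](O[Si](C)(C)C(C)(C)C)[C@@](O[Si](CC)(CC)CC)(C=C)C=C1I | intermediate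
12 | (S)-3-bromo-2-methylpropan-1-ol | OC[C@H](C)CBr | starting material
13 | (R)-2-methylhexan-1-ol | OC[C@H](C)CCCC | intermediate
14 | (R)-2-methylhexanal | O=C[C@H](C)CCCC | intermediate
15 | (2E,4R)-4-methyloct-2-enamide | NC(=O)/C=C/[C@H](C)CCCC | intermediate
16 | (2E,4R)-N-[(3R,4R)-4-[(tert-butyldimethylsilyl)oxy]-3-ethenyl-6-oxo-3-[(triethylsilyl)oxy]cyclohex-1-en-1-yl]-4-methyloct-2-enamide | CCCC[C@@H](C)/C=C/C(=O)NC1=C[C@](O[Si](CC)(CC)CC)(C=C)[C@H](O[Si](C)(C)C(C)(C)C)CC1=O | intermediate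
17 | (2E,4R)-N-[(3S)-3-ethenyl-6-oxo-3-[(triethylsilyl)oxy]cyclohexa-1,4-dien-1-yl]-4-methyloct-2-enamide | CCCC[C@@H](C)/C=C/C(=O)NC1=C[C@](O[Si](CC)(CC)CC)(C=C)C=CC1=O | intermediate
18 | (2E,4R)-N-[(1S,5R,6R)-5-ethenyl-2-oxo-5-[(triethylsilyl)oxy]-7-oxabicyclo[4.1.0]hept-3-en-3-yl]-4-methyloct-2-enamide | CCCC[C@@H](C)/C=C/C(=O)NC1=C[C@](O[Si](CC)(CC)CC)(C=C)[C@@H]2O[C@@H]2C1=O | intermediate
19 | 2-(diethoxyphosphoryl)acetic acid | CCOP(=O)(CC(=O)O)OCC | starting material
20 | 2-amino-3-hydroxycyclopent-2-en-1-one hydrochloride | NC1=C(O)CCC1=O.Cl | starting material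
21 | diethyl [2-[(2-hydroxy-5-oxocyclopent-1-en-1-yl)amino]-2-oxoethyl]phosphonate | CCOP(=O)(CC(=O)NC1=C(O)CCC1=O)OCC | intermediate
22 | (E)-3-iodoprop-2-en-1-ol | OC/C=C/I | starting material
23 | (E)-3-iodoprop-2-enal | O=C/C=C/I | intermediate
24 | (2E,4E)-N-(2-hydroxy-5-oxocyclopent-1-en-1-yl)-5-iodopenta-2,4-dienamide | I/C=C/C=C/C(=O)NC1=C(O)CCC1=O | intermediate
25 | (2E,4R)-N-[(1S,5R,6R)-5-[(1E,3E,5E)-7-[(2-hydroxy-5-oxocyclopent-1-en-1-yl)amino]-7-oxohepta-1,3,5-trien-1-yl]-2-oxo-5-[(triethylsilyl)oxy]-7-oxabicyclo[4.1.0]hept-3-en-3-yl]-4-methyloct-2-enamide | CCCC[C@@H](C)/C=C/C(=O)NC1=C[C@](O[Si](CC)(CC)CC)(/C=C/C=C/C=C/C(=O)NC2=C(O)CCC2=O)[C@@H]2O[C@@H]2C1=O | intermediate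
26 | (2E,4R)-N-[(1S,5R,6R)-5-hydroxy-5-[(1E,3E,5E)-7-[(2-hydroxy-5-oxocyclopent-1-en-1-yl)amino]-7-oxohepta-1,3,5-trien-1-yl]-2-oxo-7-oxabicyclo[4.1.0]hept-3-en-3-yl]-4-methyloct-2-enamide | CCCC[C@@H](C)/C=C/C(=O)NC1=C[C@](O)(/C=C/C=C/C=C/C(=O)NC2=C(O)CCC2=O)[C@@H]2O[C@@H]2C1=O | target

**Step count**
Total: 15 steps. Longest linear sequence: 11 steps (1–7, 10, 11, 14, 15).

**Steps most likely to fail, with fallbacks**

Step 4 (vinyl addition). The facial selectivity fixes the absolute configuration of the core, and the lactone is a competing electrophile. The fallback sets out from 4 and uses the slimmer ethynyl nucleophile, which attacks axially more cleanly: HC≡CMgBr in THF at −78 °C gives (1R,3R,4R,5R)-3-[(tert-butyldimethylsilyl)oxy]-4-ethynyl-1,4-dihydroxy-6-oxabicyclo[3.2.1]octan-7-one F1. Semi-hydrogenation of the alkyne (H2, Pd on CaCO3 poisoned with Pb(OAc)2, quinoline, EtOAc) brings the route back at 5.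

Step 10 (the proposed light-driven nickel C–N coupling). The amidate may not transmetalate, or base may expel the silanol too early. The fallback sets out from 11 and changes the order: DBU in CH2Cl2 first removes the silanol to give (4S)-4-ethenyl-2-iodo-4-[(triethylsilyl)oxy]cyclohexa-2,5-dien-1-one F2, which has no base-labile group left. F2 is then coupled with 15 by the established thermal palladium-catalysed amidation of vinyl halides (Pd2(dba)3, Xantphos, Cs2CO3, dioxane, 50 °C). This comes back to the route at dienone 17, which is isolated and epoxidised with t-BuOOH/DBU as in the second half of step 11.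

Step 14 (Heck reaction on a vinyl group next to a quaternary, silyloxy-bearing carbon, with a sensitive iododiene). The fallback sets out from 18: cross-metathesis with vinylboronic acid pinacol ester (second-generation Hoveyda–Grubbs catalyst RuCl2(H2IMes)(=CH-C6H4-2-OiPr), CH2Cl2, 40 °C) gives (2E,4R)-4-methyl-N-[(1S,5R,6R)-2-oxo-5-[(E)-2-(4,4,5,5-tetramethyl-1,3,2-dioxaborolan-2-yl)ethenyl]-5-[(triethylsilyl)oxy]-7-oxabicyclo[4.1.0]hept-3-en-3-yl]oct-2-enamide F3. Suzuki–Miyaura coupling of F3 with iodide 24 (Pd(dppf)Cl2, K3PO4, THF/H2O, rt) comes back to the route at 25.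

**Further compounds**
F1 | step 4 | (1R,3R,4R,5R)-3-[(tert-butyldimethylsilyl)oxy]-4-ethynyl-1,4-dihydroxy-6-oxabicyclo[3.2.1]octan-7-one | O[C@@]12C[C@@H](O[Si](C)(C)C(C)(C)C)[C@@](O)(C#C)[C@@H](C1)OC2=O
F2 | step 10 | (4S)-4-ethenyl-2-iodo-4-[(triethylsilyl)oxy]cyclohexa-2,5-dien-1-one | O=C1C=C[C@@](O[Si](CC)(CC)CC)(C=C)C=C1I
F3 | step 14 | (2E,4R)-4-methyl-N-[(1S,5R,6R)-2-oxo-5-[(E)-2-(4,4,5,5-tetramethyl-1,3,2-dioxaborolan-2-yl)ethenyl]-5-[(triethylsilyl)oxy]-7-oxabicyclo[4.1.0]hept-3-en-3-yl]oct-2-enamide | CCCC[C@@H](C)/C=C/C(=O)NC1=C[C@](O[Si](CC)(CC)CC)(/C=C/B3OC(C)(C)C(C)(C)O3)[C@@H]2O[C@@H]2C1=O
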